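**Retrosynthetic overview**
1. Target 42 ⇐ silyl-protected lactone 41 by one fluoride deprotection; the bridged δ-lactone (C2 acid onto 8-OH) is the last ring closed (39 → 41).
2. The C8/C9/C11 array ⇐ α,β-epoxy ketone 34 (SmI2 opening, then hydroxyl-directed 1,3-anti reduction); the C9–C11 bond ⇐ Nozaki–Hiyama–Kishi union of enol triflate 20 with aldehyde 31 (C13 from a Sharpless epoxidation).
3. 20 ⇐ enone 9: C5–C4 bond by Mukaiyama–Michael addition of ketene silyl acetal 14, quaternary C10 by enolate alkylation with methyl bromoacetate.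
4. Carbocycle 9 ⇐ keto aldehyde 7 by intramolecular aldol condensation; 7 ⇐ pentan-3-one + (R)-benzyl glycidyl ether.
5. Ring order: cyclohexane first (step 5), lactone last (step 26).

Assumption and numbering (one line): the SMILES is read as drawn, i.e. (5S,6R,8S,9R,10R,11S,13S) in seco-labdane numbering — ring C5–C10; "C1 arm" = C1H2–C2O2R on C10; "C4 arm" = C4Me2–C3O2R on C5; side chain C11–C15 on C9; C17 = 8-methyl, C20 = 10-methyl.

**Route**

Step 1
Reactants: 1 pentan-3-one; 2 (R)-benzyl glycidyl ether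
Product: 4 (6R)-7-(benzyloxy)-6-hydroxy-4-methylheptan-3-one (C4 epimers), via lithium pent-2-en-3-olate 3 (not isolated)
Conditions: LDA, THF, −78 °C; then 2, LiClO4, −78 °C → rt; aq. NH4Cl
Reagents that add atoms: none
Why: Enolate alkylation by SN2 opening of the terminal epoxide at CH2 (LiClO4-assisted) brings the C6 carbinol centre unchanged from the chiral pool, while the new methyl-bearing carbon (future C8) forms as an epimer mixture that step 10 erases.

Step 2
Reactants: 4 hydroxy ketone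
Product: 5 (6R)-7-(benzyloxy)-6-[(tert-butyldimethylsilyl)oxy]-4-methylheptan-3-one
Conditions: TBSCl, imidazole, DMF, rt
Reagents that add atoms: tert-butylchlorodimethylsilane, CC(C)(C)[Si](C)(C)Cl
Why: Imidazole-mediated silylation of the secondary alcohol masks 6-OH until step 27 and prevents hemiketal formation.

Step 3
Reactants: 5 benzyl ether
Product: 6 (6R)-6-[(tert-butyldimethylsilyl)oxy]-7-hydroxy-4-methylheptan-3-one
Conditions: H2 (1 atm), 10% Pd/C, EtOAc, rt
Reagents that add atoms: none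
Why: Hydrogenolysis removes the benzyl ether under neutral conditions that leave the ketone and silyl ether alone.

Step 4
Reactants: 6 primary alcohol
Product: 7 (2R)-2-[(tert-butyldimethylsilyl)oxy]-4-methyl-5-oxoheptanal
Conditions: Dess–Martin periodinane, NaHCO3, CH2Cl2, 0 °C → rt
Reagents that add atoms: none
Why: Buffered Dess–Martin oxidation gives the α-silyloxy aldehyde without epimerising C6.

Step 5
Reactants: 7 keto aldehyde
Product: 9 (4R)-4-[(tert-butyldimethylsilyl)oxy]-2,6-dimethylcyclohex-2-en-1-one, via aldol adduct 8 (not isolated)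
Conditions: CSA (10 mol %), toluene, 60 °C
Reagents that add atoms: none
Why: Acid-catalysed intramolecular aldol condensation closes the carbocycle, because only the enol of the ethyl ketone CH2 (future C10) reaches the aldehyde through a six-membered transition state and dehydration of 8 gives the conjugated enone with C6 untouched.

Step 6
Reactants: 10 2-methylpropanoyl chloride; 11 2-(trimethylsilyl)ethanol
Product: 12 2-(trimethylsilyl)ethyl 2-methylpropanoate
Conditions: pyridine, DMAP (cat.), CH2Cl2, 0 °C → rt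
Reagents that add atoms: none
Why: Acylation of the alcohol gives a fluoride-cleavable ester that becomes the C3 carboxyl.

Step 7
Reactants: 12 ester
Product: 14 2-methyl-1-[2-(trimethylsilyl)ethoxy]-1-(trimethylsilyloxy)prop-1-ene, via lithium ester enolate 13 (not isolated)
Conditions: LDA, THF, −78 °C; TMSCl, −78 °C → rt
Reagents that add atoms: chlorotrimethylsilane, C[Si](C)(C)Cl
Why: Enolisation and O-silylation give the ketene silyl acetal, which has no E/Z issue since the α-carbon carries two methyls.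

Step 8
Reactants: 9 enone; 14 ketene silyl acetal
Product: 15 2-(trimethylsilyl)ethyl 2-[(1S,6R)-6-[(tert-butyldimethylsilyl)oxy]-2,4-dimethyl-3-(trimethylsilyloxy)cyclohex-2-en-1-yl]-2-methylpropanoate
Conditions: TMSOTf (10 mol %), CH2Cl2, −78 °C; then Et3N
Reagents that add atoms: none
Why: Mukaiyama–Michael addition puts the C4 arm on C5 from the face opposite the 4-silyloxy group (C5 S, trans to C6), and silyl transfer leaves a regiodefined enol ether.

Step 9
Reactants: 15 silyl enol ether; 16 methyl bromoacetate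
Product: 18 ketone (5S,6R,10R) with C1 arm as methyl ester, via lithium enolate 17 (not isolated)
Conditions: MeLi, THF, 0 °C; then DMPU, 16, −78 → −20 °C
Reagents that add atoms: none
Why: MeLi unmasks the regiospecific enolate, which is alkylated at C10 from the face anti to the bulky C5 substituent, creating the quaternary centre with the C1 arm trans to the C4 arm.

Step 10
Reactants: 18 ketone
Product: 20 enol triflate (C9–OTf with C8=C9), via potassium enolate 19 (not isolated)
Conditions: KHMDS, THF, −78 °C; PhNTf2, −78 → 0 °C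
Reagents that add atoms: N-phenylbis(trifluoromethanesulfonimide), O=S(=O)(N(c1ccccc1)S(=O)(=O)C(F)(F)F)C(F)(F)F
Why: C8 carries the only α-hydrogen, so enolisation and O-triflation give one tetrasubstituted enol triflate and remove the C8 epimer mixture.

Step 11
Reactants: 21 but-3-yn-1-ol
Product: 23 1-[(but-3-yn-1-yloxy)methyl]-4-methoxybenzene, via sodium but-3-yn-1-olate 22 (not isolated)
Conditions: NaH, THF/DMF, 0 °C; PMBCl, Bu4NI (cat.), rt
Reagents that add atoms: 4-methoxybenzyl chloride, COc1ccc(CCl)cc1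
Why: Williamson etherification installs a PMB group that is orthogonal to the later silyl ethers.

Step 12
Reactants: 23 alkyne
Product: 25 (E)-5-[(4-methoxybenzyl)oxy]-3-methylpent-2-en-1-ol, via alkenyldimethylalane 24 (not isolated)
Conditions: Me3Al, Cp2ZrCl2 (0.25 equiv), CH2Cl2, 0 °C → rt; then (CH2O)n, THF, rt
Reagents that add atoms: trimethylaluminium, C[Al](C)C; formaldehyde (as paraformaldehyde), C=O
Why: Negishi carboalumination adds Me–Al syn across the alkyne with Al at the terminus, and hydroxymethylation with retention gives only the (E)-allylic alcohol.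

Step 13
Reactants: 25 allylic alcohol
Product: 26 [(2S,3S)-3-{2-[(4-methoxybenzyl)oxy]ethyl}-3-methyloxiran-2-yl]methanol
Conditions: Ti(OiPr)4 (10 mol %), L-(+)-diethyl tartrate, t-BuOOH, 4 Å MS, CH2Cl2, −20 °C
Reagents that add atoms: tert-butyl hydroperoxide, CC(C)(C)OO
Why: Sharpless asymmetric epoxidation with the L-tartrate delivers oxygen to one face of the (E)-allylic alcohol (as for geraniol), fixing the future C13 as S.

Step 14
Reactants: 26 epoxy alcohol
Product: 27 (2R,3S)-2-(iodomethyl)-3-{2-[(4-methoxybenzyl)oxy]ethyl}-3-methyloxirane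
Conditions: I2, PPh3, imidazole, CH2Cl2, 0 °C
Reagents that add atoms: iodine, [I][I]
Why: Appel-type iodination converts the primary alcohol into the iodide without opening the epoxide.

Step 15
Reactants: 27 epoxy iodide
Product: 28 (3S)-5-[(4-methoxybenzyl)oxy]-3-methylpent-1-en-3-ol
Conditions: Zn dust, AcOH, EtOH, rt → 50 °C
Reagents that add atoms: none
Why: Zinc inserts into the C–I bond and β-elimination opens the epoxide, giving the tertiary allylic alcohol with its C–O centre untouched.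

Step 16
Reactants: 28 tertiary alcohol
Product: 29 (3S)-5-[(4-methoxybenzyl)oxy]-3-methyl-3-[(triethylsilyl)oxy]pent-1-ene
Conditions: TESOTf, 2,6-lutidine, CH2Cl2, −78 → 0 °C
Reagents that add atoms: triethylsilyl trifluoromethanesulfonate, CC[Si](CC)(CC)OS(=O)(=O)C(F)(F)F
Why: The reactive silyl triflate silylates the hindered tertiary alcohol.

Step 17
Reactants: 29 PMB ether
Product: 30 (3S)-3-methyl-3-[(triethylsilyl)oxy]pent-4-en-1-ol
Conditions: DDQ, CH2Cl2/pH 7 buffer, 0 °C
Reagents that add atoms: none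
Why: DDQ oxidises the electron-rich PMB ether and water releases the primary alcohol, leaving the silyl ether and vinyl group alone.

Step 18
Reactants: 30 primary alcohol
Product: 31 (3S)-3-methyl-3-[(triethylsilyl)oxy]pent-4-enal
Conditions: Dess–Martin periodinane, NaHCO3, CH2Cl2, 0 °C → rt
Reagents that add atoms: none
Why: Buffered Dess–Martin oxidation gives the β-silyloxy aldehyde without β-elimination.

Step 19
Reactants: 20 enol triflate; 31 aldehyde
Product: 32 allylic alcohol (5S,6R,10R,13S; C11 epimers)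
Conditions: CrCl2 (6 equiv), NiCl2 (2 mol %), DMF/DMSO, rt
Reagents that add atoms: none
Why: Nozaki–Hiyama–Kishi coupling, in which zerovalent nickel inserts into the C–OTf bond and the derived alkenyl species of trivalent chromium adds only to the aldehyde (esters untouched), forms C9–C11; the C11 ratio is irrelevant because step 20 oxidises it.

Step 20
Reactants: 32 allylic alcohols
Product: 33 enone (C11 ketone conjugated to C8=C9)
Conditions: Dess–Martin periodinane, NaHCO3, CH2Cl2, rt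
Reagents that add atoms: none
Why: Oxidation converges both C11 epimers on one enone.

Step 21
Reactants: 33 enone
Product: 34 8,9-epoxy ketone (5S,6R,8S,9R,10R,13S)
Conditions: mCPBA, NaHCO3, CH2Cl2, 0 °C
Reagents that add atoms: 3-chloroperbenzoic acid, OOC(=O)c1cccc(Cl)c1
Why: Prilezhaev epoxidation picks the tetrasubstituted, twisted ring alkene over the vinyl group, and with the ring locked by the equatorial C5 and C6 groups the peracid comes anti to the axial C10 methyl, placing the epoxide oxygen cis to the C1 arm.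

Step 22
Reactants: 34 epoxy ketone
Product: 36 β-hydroxy ketone (5S,6R,8S,9S,10R,13S), via samarium enolate 35 (not isolated)
Conditions: SmI2 (2.5 equiv), THF/MeOH, −90 °C
Reagents that add atoms: none
Why: Two-electron reduction cleaves the Cα–O bond of the α,β-epoxy ketone with the C8–O centre retained, and the enolate of trivalent samarium is protonated at C9 from the face opposite the two axial methyls, leaving the acyl group equatorial.

Step 23
Reactants: 36 β-hydroxy ketone
Product: 37 anti-8,11-diol (5S,6R,8S,9R,10R,11S,13S)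
Conditions: Me4NBH(OAc)3, MeCN/AcOH, −30 → 0 °C
Reagents that add atoms: none
Why: Evans–Saksena reduction, in which boron bound to 8-OH delivers hydride intramolecularly through a chair transition state, gives the 1,3-anti diol and so 11S.

Step 24
Reactants: 37 diol
Product: 38 11-O-triethylsilyl ether with free tertiary 8-OH
Conditions: TESCl, imidazole, DMAP (cat.), DMF, rt (used at once after step 23)
Reagents that add atoms: chlorotriethylsilane, CC[Si](Cl)(CC)CC
Why: The silyl chloride silylates only the secondary 11-OH, which blocks the competing fused lactone from O11.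

Step 25
Reactants: 38 methyl ester
Product: 39 C2 carboxylic acid
Conditions: LiOH, THF/MeOH/H2O, rt; then 0.5 M HCl to pH 4
Reagents that add atoms: none
Why: Saponification cleaves the unhindered methyl ester while the α,α-dimethyl 2-(trimethylsilyl)ethyl ester on the congested C4 resists hydroxide.

Step 26
Reactants: 39 hydroxy acid
Product: 41 fully protected bridged lactone, via mixed anhydride 40 (not isolated)
Conditions: 2,4,6-trichlorobenzoyl chloride, Et3N, THF, rt; then DMAP, toluene, 60 °C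
Reagents that add atoms: none
Why: Yamaguchi lactonisation acylates the only free hydroxyl, 8-OH, which is cis to the C1 arm, so the bridged δ-lactone closes without touching a stereocentre.

Step 27
Reactants: 41 protected lactone
Product: 42 target acid
Conditions: TBAF (excess), THF, 0 → 40 °C; then 0.5 M HCl to pH 4
Reagents that add atoms: none
Why: Fluoride cleaves the three silyl ethers and fragments the 2-(trimethylsilyl)ethyl ester by β-elimination, conditions that the lactone and the tertiary allylic alcohol survive.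

**Compound list**
1 | pentan-3-one | CCC(=O)CC | starting material
2 | (R)-benzyl glycidyl ether, (2R)-2-[(benzyloxy)methyl]oxirane | C(OC[C@H]1CO1)c1ccccc1 | starting material
3 | lithium pent-2-en-3-olate (not isolated) | CC=C(CC)[O-].[Li+] | intermediate
4 | (6R)-7-(benzyloxy)-6-hydroxy-4-methylheptan-3-one, C4 epimers | CCC(=O)C(C)C[C@@H](O)COCc1ccccc1 | intermediate
5 | (6R)-7-(benzyloxy)-6-[(tert-butyldimethylsilyl)oxy]-4-methylheptan-3-one | CCC(=O)C(C)C[C@@H](O[Si](C)(C)C(C)(C)C)COCc1ccccc1 | intermediate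
6 | (6R)-6-[(tert-butyldimethylsilyl)oxy]-7-hydroxy-4-methylheptan-3-one | CCC(=O)C(C)C[C@@H](O[Si](C)(C)C(C)(C)C)CO | intermediate
7 | (2R)-2-[(tert-butyldimethylsilyl)oxy]-4-methyl-5-oxoheptanal | CCC(=O)C(C)C[C@@H](O[Si](C)(C)C(C)(C)C)C=O | intermediate
8 | (4R)-4-[(tert-butyldimethylsilyl)oxy]-3-hydroxy-2,6-dimethylcyclohexan-1-one, aldol adduct (not isolated) | CC1C(O)[C@H](O[Si](C)(C)C(C)(C)C)CC(C)C1=O | intermediate
9 | (4R)-4-[(tert-butyldimethylsilyl)oxy]-2,6-dimethylcyclohex-2-en-1-one, C6 epimers | CC1=C[C@H](O[Si](C)(C)C(C)(C)C)CC(C)C1=O | intermediate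
10 | 2-methylpropanoyl chloride | CC(C)C(Cl)=O | starting material
11 | 2-(trimethylsilyl)ethanol | C[Si](C)(C)CCO | starting material
12 | 2-(trimethylsilyl)ethyl 2-methylpropanoate | CC(C)C(=O)OCC[Si](C)(C)C | intermediate
13 | lithium enolate of 12 (not isolated) | CC(C)=C([O-])OCC[Si](C)(C)C.[Li+] | intermediate
14 | 2-methyl-1-[2-(trimethylsilyl)ethoxy]-1-(trimethylsilyloxy)prop-1-ene | CC(C)=C(O[Si](C)(C)C)OCC[Si](C)(C)C | intermediate
15 | 2-(trimethylsilyl)ethyl 2-[(1S,6R)-6-[(tert-butyldimethylsilyl)oxy]-2,4-dimethyl-3-(trimethylsilyloxy)cyclohex-2-en-1-yl]-2-methylpropanoate (C4 arm trans to OTBS) | CC1=C(O[Si](C)(C)C)C(C)C[C@@H](O[Si](C)(C)C(C)(C)C)[C@@H]1C(C)(C)C(=O)OCC[Si](C)(C)C | intermediate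
16 | methyl bromoacetate | COC(=O)CBr | starting material
17 | lithium enolate from 15 (not isolated) | CC1=C([O-])C(C)C[C@@H](O[Si](C)(C)C(C)(C)C)[C@@H]1C(C)(C)C(=O)OCC[Si](C)(C)C.[Li+] | intermediate
18 | methyl 2-[(1R,2S,3R)-3-[(tert-butyldimethylsilyl)oxy]-1,5-dimethyl-2-{2-methyl-1-oxo-1-[2-(trimethylsilyl)ethoxy]propan-2-yl}-6-oxocyclohexyl]acetate (C1 arm trans to C4 arm; 5-methyl epimers) | C[C@]1(CC(=O)OC)C(=O)C(C)C[C@@H](O[Si](C)(C)C(C)(C)C)[C@@H]1C(C)(C)C(=O)OCC[Si](C)(C)C | intermediate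
19 | potassium enolate of 18 (not isolated) | C[C@]1(CC(=O)OC)C([O-])=C(C)C[C@@H](O[Si](C)(C)C(C)(C)C)[C@@H]1C(C)(C)C(=O)OCC[Si](C)(C)C.[K+] | intermediate
20 | methyl 2-[(1R,5R,6S)-5-[(tert-butyldimethylsilyl)oxy]-1,3-dimethyl-6-{2-methyl-1-oxo-1-[2-(trimethylsilyl)ethoxy]propan-2-yl}-2-(trifluoromethylsulfonyloxy)cyclohex-2-en-1-yl]acetate | C[C@]1(CC(=O)OC)C(OS(=O)(=O)C(F)(F)F)=C(C)C[C@@H](O[Si](C)(C)C(C)(C)C)[C@@H]1C(C)(C)C(=O)OCC[Si](C)(C)C | intermediate
21 | but-3-yn-1-ol | C#CCCO | starting material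
22 | sodium but-3-yn-1-olate (not isolated) | C#CCC[O-].[Na+] | intermediate
23 | 1-[(but-3-yn-1-yloxy)methyl]-4-methoxybenzene | C#CCCOCc1ccc(OC)cc1 | intermediate
24 | (E)-alkenyldimethylalane from 23 (not isolated) | C[Al](C)/C=C(\C)CCOCc1ccc(OC)cc1 | intermediate
25 | (E)-5-[(4-methoxybenzyl)oxy]-3-methylpent-2-en-1-ol | OC/C=C(\C)CCOCc1ccc(OC)cc1 | intermediate
26 | [(2S,3S)-3-{2-[(4-methoxybenzyl)oxy]ethyl}-3-methyloxiran-2-yl]methanol | OC[C@@H]1O[C@@]1(C)CCOCc1ccc(OC)cc1 | intermediate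
27 | (2R,3S)-2-(iodomethyl)-3-{2-[(4-methoxybenzyl)oxy]ethyl}-3-methyloxirane | IC[C@@H]1O[C@@]1(C)CCOCc1ccc(OC)cc1 | intermediate
28 | (3S)-5-[(4-methoxybenzyl)oxy]-3-methylpent-1-en-3-ol | C=C[C@@](C)(O)CCOCc1ccc(OC)cc1 | intermediate
29 | (3S)-5-[(4-methoxybenzyl)oxy]-3-methyl-3-[(triethylsilyl)oxy]pent-1-ene | C=C[C@@](C)(O[Si](CC)(CC)CC)CCOCc1ccc(OC)cc1 | intermediate
30 | (3S)-3-methyl-3-[(triethylsilyl)oxy]pent-4-en-1-ol | C=C[C@@](C)(O[Si](CC)(CC)CC)CCO | intermediate
31 | (3S)-3-methyl-3-[(triethylsilyl)oxy]pent-4-enal | C=C[C@@](C)(O[Si](CC)(CC)CC)CC=O | intermediate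
32 | NHK allylic alcohol: 20 with (3S)-1-hydroxy-3-methyl-3-[(triethylsilyl)oxy]pent-4-en-1-yl in place of OTf; (5S,6R,10R,13S), C11 epimers | C=C[C@@](C)(O[Si](CC)(CC)CC)CC(O)C1=C(C)C[C@@H](O[Si](C)(C)C(C)(C)C)[C@H](C(C)(C)C(=O)OCC[Si](C)(C)C)[C@@]1(C)CC(=O)OC | intermediate
33 | enone: 32 with C11 ketone; (5S,6R,10R,13S) | C=C[C@@](C)(O[Si](CC)(CC)CC)CC(=O)C1=C(C)C[C@@H](O[Si](C)(C)C(C)(C)C)[C@H](C(C)(C)C(=O)OCC[Si](C)(C)C)[C@@]1(C)CC(=O)OC | intermediate
34 | 8,9-epoxide of 33, oxygen cis to the C1 arm; (5S,6R,8S,9R,10R,13S) | C=C[C@@](C)(O[Si](CC)(CC)CC)CC(=O)[C@]12O[C@@]1(C)C[C@@H](O[Si](C)(C)C(C)(C)C)[C@H](C(C)(C)C(=O)OCC[Si](C)(C)C)[C@@]2(C)CC(=O)OC | intermediate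
35 | samarium enolate/alkoxide from 34 (not isolated) | C=C[C@@](C)(O[Si](CC)(CC)CC)CC([O-])=C1[C@@](C)([O-])C[C@@H](O[Si](C)(C)C(C)(C)C)[C@H](C(C)(C)C(=O)OCC[Si](C)(C)C)[C@@]1(C)CC(=O)OC.[Sm+3].[Sm+3].[I-].[I-].[I-].[I-] | intermediate
36 | β-hydroxy ketone: 8-OH cis to the C1 arm, 9-H cis to it, C11 ketone; (5S,6R,8S,9S,10R,13S) | C=C[C@@](C)(O[Si](CC)(CC)CC)CC(=O)[C@@H]1[C@@](C)(O)C[C@@H](O[Si](C)(C)C(C)(C)C)[C@H](C(C)(C)C(=O)OCC[Si](C)(C)C)[C@@]1(C)CC(=O)OC | intermediate
37 | anti-8,11-diol; (5S,6R,8S,9R,10R,11S,13S) | C=C[C@@](C)(O[Si](CC)(CC)CC)C[C@H](O)[C@@H]1[C@@](C)(O)C[C@@H](O[Si](C)(C)C(C)(C)C)[C@H](C(C)(C)C(=O)OCC[Si](C)(C)C)[C@@]1(C)CC(=O)OC | intermediate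
38 | 11-O-triethylsilyl ether of 37 (8-OH free, C2 methyl ester) | C=C[C@@](C)(O[Si](CC)(CC)CC)C[C@H](O[Si](CC)(CC)CC)[C@@H]1[C@@](C)(O)C[C@@H](O[Si](C)(C)C(C)(C)C)[C@H](C(C)(C)C(=O)OCC[Si](C)(C)C)[C@@]1(C)CC(=O)OC | intermediate
39 | C2 carboxylic acid of 38 | C=C[C@@](C)(O[Si](CC)(CC)CC)C[C@H](O[Si](CC)(CC)CC)[C@@H]1[C@@](C)(O)C[C@@H](O[Si](C)(C)C(C)(C)C)[C@H](C(C)(C)C(=O)OCC[Si](C)(C)C)[C@@]1(C)CC(=O)O | intermediate
40 | mixed anhydride of 39 with 2,4,6-trichlorobenzoic acid (not isolated) | C=C[C@@](C)(O[Si](CC)(CC)CC)C[C@H](O[Si](CC)(CC)CC)[C@@H]1[C@@](C)(O)C[C@@H](O[Si](C)(C)C(C)(C)C)[C@H](C(C)(C)C(=O)OCC[Si](C)(C)C)[C@@]1(C)CC(=O)OC(=O)c1c(Cl)cc(Cl)cc1Cl | intermediate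
41 | target with 6-OTBS, 11-OTES, 13-OTES and C3 2-(trimethylsilyl)ethyl ester | C=C[C@@](C)(O[Si](CC)(CC)CC)C[C@H](O[Si](CC)(CC)CC)[C@H]1[C@]2(C)CC(=O)O[C@@]1(C)C[C@@H](O[Si](C)(C)C(C)(C)C)[C@@H]2C(C)(C)C(=O)OCC[Si](C)(C)C | intermediate
42 | CNP0297019.2, (5S,6R,8S,9R,10R,11S,13S) | C=C[C@@](C)(O)C[C@H](O)[C@H]1[C@]2(C)CC(=O)O[C@@]1(C)C[C@@H](O)[C@@H]2C(C)(C)C(=O)O | target

**Totals**
Total step count: 27. Longest linear sequence: 17 steps (1–5, 8–10, 19–27; the side-chain branch 11–18 then 19–27 is equally long), i.e. 17/27 = 0.63 of the total.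

**Three steps most likely to fail, with fallbacks**

Step 9 (alkylation to the quaternary C10 beside the CMe2-bearing C5 may stall or O-alkylate). The fallback sets out from 15 and comes back at 18. Tsuji–Trost allylation of the silyl enol ether (allyl methyl carbonate, Pd2(dba)3, dppe, THF) uses a soft π-allyl electrophile that tolerates the congestion and again enters anti to the C4 arm, giving allyl ketone F1. OsO4 (cat.)/NaIO4/2,6-lutidine cleaves the terminal alkene to aldehyde F2. NaClO2/NaH2PO4/2-methylbut-2-ene gives acid F3, and MeI/K2CO3 in DMF returns 18.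

Step 19 (NHK coupling of the hindered tetrasubstituted triflate). The fallback sets out from 20 and 31 and comes back at 33, skipping 32. Hexamethylditin, Pd(PPh3)4 and LiCl in dioxane at 90 °C convert 20 into alkenylstannane F4. Aldehyde 31 is oxidised with NaClO2 to acid F5, and 1-chloro-N,N,2-trimethylprop-1-en-1-amine converts it under neutral conditions into acid chloride F6. Stille acylation of F6 by F4 (Pd2(dba)3, tri(2-furyl)phosphine, CuCl, THF, 50 °C) gives enone 33 directly.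

Step 26 (acylation of the tertiary 8-OH needs the ring to leave its chair and may fail). The fallback sets out from 38 and comes back at 41. SOCl2/pyridine at −20 °C dehydrates the equatorial tertiary alcohol towards the methyl group, giving exocyclic alkene F7. LiOH gives alkene acid F8. Iodolactonisation (I2, NaHCO3, MeCN, 0 °C) closes the lactone 6-exo at the tertiary carbon, with the tether forcing oxygen cis to the C1 arm, giving iodomethyl lactone F9. Bu3SnH/AIBN in toluene at 80 °C removes iodine to give 41.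

Further compounds
F1 | step 9 | allyl ketone: 18 with CH2CH=CH2 in place of CH2CO2Me on C10 | C[C@]1(CC=C)C(=O)C(C)C[C@@H](O[Si](C)(C)C(C)(C)C)[C@@H]1C(C)(C)C(=O)OCC[Si](C)(C)C
F2 | step 9 | aldehyde: 18 with CH2CHO in place of CH2CO2Me | C[C@]1(CC=O)C(=O)C(C)C[C@@H](O[Si](C)(C)C(C)(C)C)[C@@H]1C(C)(C)C(=O)OCC[Si](C)(C)C
F3 | step 9 | acid: 18 with CH2CO2H in place of CH2CO2Me | C[C@]1(CC(=O)O)C(=O)C(C)C[C@@H](O[Si](C)(C)C(C)(C)C)[C@@H]1C(C)(C)C(=O)OCC[Si](C)(C)C
F4 | step 19 | alkenylstannane: 20 with SnMe3 in place of OTf | C[C@]1(CC(=O)OC)C([Sn](C)(C)C)=C(C)C[C@@H](O[Si](C)(C)C(C)(C)C)[C@@H]1C(C)(C)C(=O)OCC[Si](C)(C)C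
F5 | step 19 | (3S)-3-methyl-3-[(triethylsilyl)oxy]pent-4-enoic acid | C=C[C@@](C)(O[Si](CC)(CC)CC)CC(=O)O
F6 | step 19 | (3S)-3-methyl-3-[(triethylsilyl)oxy]pent-4-enoyl chloride | C=C[C@@](C)(O[Si](CC)(CC)CC)CC(Cl)=O
F7 | step 26 | 8(17)-exocyclic alkene: 38 minus water | C=C[C@@](C)(O[Si](CC)(CC)CC)C[C@H](O[Si](CC)(CC)CC)[C@@H]1C(=C)C[C@@H](O[Si](C)(C)C(C)(C)C)[C@H](C(C)(C)C(=O)OCC[Si](C)(C)C)[C@@]1(C)CC(=O)OC
F8 | step 26 | C2 carboxylic acid of F7 | C=C[C@@](C)(O[Si](CC)(CC)CC)C[C@H](O[Si](CC)(CC)CC)[C@@H]1C(=C)C[C@@H](O[Si](C)(C)C(C)(C)C)[C@H](C(C)(C)C(=O)OCC[Si](C)(C)C)[C@@]1(C)CC(=O)O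
F9 | step 26 | iodomethyl lactone: 41 with CH2I in place of the 8-methyl | C=C[C@@](C)(O[Si](CC)(CC)CC)C[C@H](O[Si](CC)(CC)CC)[C@H]1[C@]2(C)CC(=O)O[C@@]1(C[I])C[C@@H](O[Si](C)(C)C(C)(C)C)[C@@H]2C(C)(C)C(=O)OCC[Si](C)(C)C
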